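## Structural features

Artoindonesianin R (26) is a flavone: a benzo-fused 4-pyranone (rings A and C share the C4a–C8a bond) that carries ring B on C2 through one aryl–vinyl C–C bond and a 3-methylbut-2-enyl (prenyl) chain on C3. Ring A bears hydroxyls at C5 (chelated to the C4 carbonyl) and C7, which with O1 on C8a make a 1,3,5-trioxygenated benzene. Ring B bears methoxyls at C2' and C4' and a free hydroxyl at C5'. The molecule has no stereocentre and no double bond with geometry, so every problem is one of regiochemistry and chemoselectivity. The fragile parts are the trisubstituted prenyl alkene (protic acid adds to it or closes it onto a neighbouring enol or phenol oxygen; hydrogenation and electrophilic oxidants attack it), the three electron-rich phenols, and the pyranone, which hydroxide or alkoxide can open at C2. The real difficulty is the crowded, fully substituted C2=C3 bond between an ortho-substituted aryl ring and the prenyl group, together with the need to keep one ring B oxygen distinct from its two methylated neighbours and to deliver the ring A oxygens free without a late oxidation or a strong-acid deprotection. The key step exploits the fact that C5–C8 of ring A, with oxygen on C5 and C7 in a meta relation, sit on the C4a–C8a bond, which is simply the C5=C6 double bond of a monocyclic 2-aryl-3-prenyl-4-pyranone: a two-carbon ketene unit on that bond plus a two-carbon oxygenated alkyne complete the resorcinol ring.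

## Logic of the disconnections

26 to 24. No skeletal bond is cut; the O–Si bonds at C7 and C5' and the C6–Si bond are put back. The reason is that free phenols would add to the ketenes of the key step and that the silicon on C6 is the trace of the alkyne partner. The gain is an endgame of one flask with fluoride and dilute acid. The demand is that C6–Si must cleave without acid strong enough to touch the prenyl alkene, which is met because C6 is ortho to two hydroxyls and para to O1.

24 to 15 and 19. The bonds C8–C8a, C7–C8, C5–C6 and C4a–C5 are cut, which removes ring A entirely. The reason is that a ketene carbonyl carbon (future C5–OH) and an ynol ether oxygen (future C7–O) arrive meta to each other by construction. The gain is that a bicyclic, trioxygenated chromone falls back to a monocyclic pyranone and a two-carbon alkyne. The demands are clean ketene generation beside a light-absorbing aryl pyranone, regioselective cycloaddition, and ring closure onto pyranone C5. Tracing the atoms through 20, 21, 22 and 23 confirms the connectivity of 15, 19 and 24: the carbonyl carbon of 15 becomes C5, its diazo carbon C8, the silicon-bearing carbon of 19 becomes C6 and its oxygen-bearing carbon C7. The structures are mutually consistent and needed no correction. The design is tightened in three respects: every phenol is absent or silylated before a ketene exists, the ketene is released with visible light that the aryl pyranone does not absorb, and the diazo compound is reached without diazomethane and without hydrogen chloride.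

15 to 13 (through 14). The bond between the ketone carbon and the diazo carbon is cut. The reason is that acylation of a silylated diazomethane is the mildest entry to a terminal diazoketone. The gain is a plain carboxylic acid. The demand is an activation that is neutral, because the prenyl alkene and the aryl silyl ether are present.

13 to 12 to 11. First the ester is restored, then the O1–C bond of the pyranone is cut to give an open 1,3,5-tricarbonyl chain. The reason is that either terminal enol oxygen can close onto the other terminal carbonyl and both modes give the same ring. The gain is an acyclic compound. The demand is a cyclodehydration without protic acid, since an enol oxygen sits within reach of the prenyl alkene.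

11 to 6 and 9 (through 10). The bond between the aroyl carbon and the chain carbon that carries the prenyl group (the later C2–C3 bond) is cut. The reason is convergence: all of ring B is on one side and the complete C3–C4–C4a–C8a chain with its prenyl group on the other, so the prenyl group is never introduced by alkylation of a diketone. The gain is two fragments of similar size. The demand is regioselective deprotonation of 9 at the methylene next to the prenyl chain and C-acylation there.

9 to 7 and 8. The bond between the oxalyl carbon and the methyl carbon of 7 is cut. The reason is that a crossed Claisen condensation with a non-enolizable diester is among the most reliable C–C bond formations. The gain is two bulk chemicals. The demand is acylation at the methyl and not the methylene side of 7.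

6 to 4 to 3 to 1 (through 5 and 2). The aryl–carbonyl bond, the O–Si bond and, formally, the aryl–oxygen bond are cut. The two functionalized positions of 1 exchange roles: the formyl carbon is excised and its ring position becomes the C5' oxygen, while the bromine marks the carbon that will bond to C2. The gain is that no metal-catalysed hydroxylation of an aryl bromide and no separate aryl ketone synthesis are needed. The demand is a halogen–metal exchange that tolerates the silyl ether.

19 to 16 (through 17 and 18). The alkyne C–O bond and the O–Si bond are cut. The reason is that an acetylide can be oxygenated to an ynolate. The gain is a commercial alkyne. The demand is silylation at oxygen and not at carbon.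

## Other disconnections considered

Alternative 1: The cut runs through C2–C1' and C3–C1'', with rings A and C bought together as chromone A1. In the forward direction the aryl Grignard reagent A2 (made from 1 in the way 4 is made, with an acetal in place of the silyl group) would add to C2 of A1 under catalysis by a monovalent copper salt. The resulting enolate would be trapped at C3 by a prenyl halide in the same flask to give trans-flavanone A3. Dehydrogenation to flavone A4 and acid removal of three acetal groups would follow.
- In its favour: two C–C bonds form in one operation, conjugate arylation of chromones is well charted, and there is no diazo compound and no photochemistry.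
- Against it here: the C3 enolate of a 2-arylchromanone can expel the ring phenoxide and open to a chalcone, so alkylation competes with ring opening. Two stereocentres are made only to be erased. The dehydrogenation needs an oxidant that spares the allylic positions of the prenyl group and three electron-rich rings. The final step exposes the prenyl alkene to acid.
- On structure: this alternative uses a ready-made phloroglucinol ring, which is simpler than building ring A.
- On mechanism: its first bond formation has closer precedent than the chosen key step and is the better of the two on that point, but it then needs a change of oxidation level that the chosen plan avoids.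
- On step economy: it should be shorter by about two steps in the longest line and is the better plan on that count. The chosen plan is preferred only because its endgame is milder.

Alternative 2: The cut is C3–C4, with the O1–C2 ether bond made beforehand. Aldehyde A5, treated with a thiazolium-derived carbene and K2CO3, would form a Breslow intermediate that adds in 6-exo fashion across the tethered alkyne to give alkylidene flavanone A6. A base-mediated hydrogen shift from C2 to the exocyclic carbon would then give flavone A4.
- In its favour: the flavone oxidation level is reached without any oxidant, which equals the chosen plan and betters Alternative 1. The reaction is catalytic and metal-free. The prenyl group is part of the enyne, so there is no alkylation regiochemistry.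
- Against it here: A5 needs an ether bond between a hindered, chelated ortho-hydroxy aldehyde and a secondary carbon that is both propargylic and benzylic to a trioxygenated ring. That centre ionizes easily, so both its formation and its survival under warm carbonate are doubtful. An aldehyde flanked by two ortho oxygens should form the Breslow intermediate slowly. In the final isomerization the dienyl anion can also be protonated at the far terminus, which would give the 3-methylbut-1-enyl isomer. Acid deprotection remains.
- On structure: it is equal to the chosen plan, since neither leaves a stereocentre.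
- On mechanism: it has two uncertain events (etherification and site of protonation) against one in the chosen plan.
- On step economy: it is about equal or slightly shorter.

Alternative 3: The cuts are C3–C4 and O1–C8a, and ring A arrives as acid chloride A8. The lithium enolate of ring B ketone A7 would be acylated at carbon by A8, and the diketone enolate oxygen would then displace an ortho fluoride to give difluoroflavone A9. Both fluorides must afterwards be exchanged for oxygen, for example with an allyl alkoxide to give A10, followed by removal of three allyl groups with a zerovalent palladium catalyst.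
- In its favour: it is the shortest assembly of the whole carbon skeleton. Regiochemistry is beyond doubt because either ortho fluoride gives the same ring. It needs no sensitive intermediate and no light. For building the skeleton it is the better plan.
- Against it here: the oxygen pattern of ring A is not delivered but must be installed by two successive nucleophilic aromatic substitutions on a chromone that is itself electrophilic at C2. The second displacement is slowed by the first alkoxy group. Incomplete exchange would leave fluoro-alkoxy mixtures that are hard to separate.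
- On structure: the chosen plan places both oxygens by construction.
- On mechanism: acylation followed by fluoride displacement is more secure than a photochemical cascade, but the fluoride exchange is less secure than the silyl cleavage that ends the chosen plan.
- On step economy: the two plans come out about equal once the exchange and deprotection steps are counted.

Key step: step 10

Assumption: 7, 8, 16, N-methoxy-N-methylcarbamoyl chloride and all reagents are taken as commercial; 9 and 11 are drawn as keto forms although they should exist largely as enols, and the enolizable sp3 centre of 11 is left uncontrolled because step 6 removes it.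

## Route

Step 1
Reactants: 1 5-bromo-2,4-dimethoxybenzaldehyde
Product: 3 5-bromo-2,4-dimethoxyphenol, via 5-bromo-2,4-dimethoxyphenyl formate 2 (not isolated)
Conditions: mCPBA, CH2Cl2, 0 °C to rt; aq. Na2S2O3/NaHCO3 wash; then K2CO3 (cat.), MeOH, rt
Reagents that add atoms: mCPBA (3-chloroperoxybenzoic acid), OOC(=O)c1cccc(Cl)c1
Why: Baeyer–Villiger oxidation of an electron-rich benzaldehyde (Dakin-type): the aryl group, activated by ortho and para methoxyls, migrates to oxygen to give formate 2, which mild methanolysis cleaves to 3; the former formyl position thereby becomes the future C5' oxygen and the bromine remains as the handle for the bond to C2.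

Step 2
Reactants: 3 5-bromo-2,4-dimethoxyphenol
Product: 4 (5-bromo-2,4-dimethoxyphenoxy)triisopropylsilane
Conditions: TIPSCl, imidazole, DMF, rt
Reagents that add atoms: TIPSCl (chlorotriisopropylsilane), CC(C)[Si](Cl)(C(C)C)C(C)C
Why: Standard silylation of a phenol; the bulky silyl ether should withstand organolithium and amide bases and the later enolate chemistry, and it leaves with fluoride in the last step together with the ring A silyl ether.

Step 3
Reactants: 4 (5-bromo-2,4-dimethoxyphenoxy)triisopropylsilane
Product: 6 N,2,4-trimethoxy-N-methyl-5-(triisopropylsilyloxy)benzamide, via [2,4-dimethoxy-5-(triisopropylsilyloxy)phenyl]lithium 5 (not isolated)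
Conditions: n-BuLi, THF, −78 °C; then cannulated into ClC(O)N(OMe)Me, THF, −78 to 0 °C
Reagents that add atoms: N-methoxy-N-methylcarbamoyl chloride, CON(C)C(Cl)=O
Why: Bromine–lithium exchange at −78 °C is faster than attack on silicon, and the carbanion of 5 is meta to the silyloxy group so no oxygen-to-carbon silyl shift is possible; inverse addition to the carbamoyl chloride should stop at the N-methoxy-N-methylamide (Weinreb amide).

Step 4
Reactants: 7 6-methylhept-5-en-2-one, 8 diethyl oxalate
Product: 9 ethyl 8-methyl-2,4-dioxonon-7-enoate
Conditions: NaOEt, EtOH, 0 °C to rt; then cold 1 M HCl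
Reagents that add atoms: none
Why: Crossed Claisen condensation: the non-enolizable, highly electrophilic diester acylates the less hindered methyl-side enolate of 7, and the product is held as its stabilized enolate until acidification.

Step 5
Reactants: 9 ethyl 8-methyl-2,4-dioxonon-7-enoate, 6 N,2,4-trimethoxy-N-methyl-5-(triisopropylsilyloxy)benzamide
Product: 11 ethyl 5-[2,4-dimethoxy-5-(triisopropylsilyloxy)benzoyl]-8-methyl-2,4-dioxonon-7-enoate (enolized, configuration at C5 undefined), via dilithium dienolate 10 (not isolated)
Conditions: 9, LiN(iPr)2 (2.2 equiv, commercial solution), THF, −78 to −20 °C; then 6, −78 to 0 °C; cold 1 M HCl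
Reagents that add atoms: none
Why: Dianion acylation of a 1,3-dicarbonyl compound: the second deprotonation occurs at C5, and this more basic carbanion terminus of 10 adds to the amide carbonyl of 6 to give a chelated tetrahedral adduct that collapses only on quench, so neither double addition nor proton transfer to unreacted 10 should interfere. The new sp3 centre is enolizable and disappears in step 6.

Step 6
Reactants: 11 ethyl 5-[2,4-dimethoxy-5-(triisopropylsilyloxy)benzoyl]-8-methyl-2,4-dioxonon-7-enoate
Product: 12 ethyl 6-[2,4-dimethoxy-5-(triisopropylsilyloxy)phenyl]-5-(3-methylbut-2-en-1-yl)-4-oxo-4H-pyran-2-carboxylate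
Conditions: PPh3, C2Cl6, Et3N, CH2Cl2, 0 °C to rt
Reagents that add atoms: none
Why: Appel-type cyclodehydration of a 1,3,5-tricarbonyl compound: Ph3PCl2 formed in the flask activates an enol (or cyclic hemiketal) oxygen, the enol oxygen at the other end closes the six-membered ring by addition–elimination, and Ph3P=O leaves. The amine-buffered medium keeps protic acid away from the prenyl alkene, which would otherwise cyclize onto the neighbouring enol oxygen, and from the aryl silyl ether.

Step 7
Reactants: 12 ethyl 6-[2,4-dimethoxy-5-(triisopropylsilyloxy)phenyl]-5-(3-methylbut-2-en-1-yl)-4-oxo-4H-pyran-2-carboxylate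
Product: 13 6-[2,4-dimethoxy-5-(triisopropylsilyloxy)phenyl]-5-(3-methylbut-2-en-1-yl)-4-oxo-4H-pyran-2-carboxylic acid
Conditions: LiOH·H2O (1.2 equiv), THF/H2O, 0 °C; then cold 1 M HCl to pH 3
Reagents that add atoms: lithium hydroxide, [Li+].[OH-]
Why: Saponification: the ester on a 4-oxo-4H-pyran-2-yl carbon is strongly activated and should hydrolyse with about one equivalent of hydroxide at 0 °C faster than hydroxide adds to the pyranone ring or attacks the hindered aryl silyl ether.

Step 8
Reactants: 13 6-[2,4-dimethoxy-5-(triisopropylsilyloxy)phenyl]-5-(3-methylbut-2-en-1-yl)-4-oxo-4H-pyran-2-carboxylic acid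
Product: 15 6-(2-diazoacetyl)-2-[2,4-dimethoxy-5-(triisopropylsilyloxy)phenyl]-3-(3-methylbut-2-en-1-yl)-4H-pyran-4-one, via pyranone-2-carbonyl chloride 14 (not isolated)
Conditions: Me2C=C(Cl)NMe2, CH2Cl2, 0 °C to rt; then TMSCHN2, MeCN/THF, 0 °C to rt, light excluded
Reagents that add atoms: TMSCHN2 (trimethylsilyldiazomethane), C[Si](C)(C)C=[N+]=[N-]
Why: The α-chloroenamine converts the acid into 14 under neutral conditions, with no hydrogen chloride that could add to the prenyl alkene; 14 has no α-hydrogen and acylates trimethylsilyldiazomethane with loss of Me3SiCl (Arndt–Eistert-type diazoketone formation), so diazomethane is not needed.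

Step 9
Reactants: 16 trimethylsilylacetylene
Product: 19 triisopropyl{[2-(trimethylsilyl)ethynyl]oxy}silane, via lithium (trimethylsilyl)acetylide 17 (not isolated), via lithium 2-(trimethylsilyl)ethynolate 18 (not isolated)
Conditions: n-BuLi, THF, −78 °C; t-BuOOLi (from t-BuOOH and LiN(SiMe3)2), −78 to 0 °C; then TIPSOTf, −78 °C; cold non-aqueous work-up, stored cold
Reagents that add atoms: tert-butyl hydroperoxide (used as its lithium salt), CC(C)(C)OO; TIPSOTf (triisopropylsilyl trifluoromethanesulfonate), CC(C)[Si](OS(=O)(=O)C(F)(F)F)(C(C)C)C(C)C
Why: Electrophilic oxygenation of acetylide 17 by the lithium peroxide gives ynolate 18, and the hard, bulky silyl triflate should silylate at oxygen because the carbon terminus is already shielded by the trimethylsilyl group (O-silylation of ynolates to silyl ynol ethers). The product is kept cold to avoid a 1,3-shift of silicon from oxygen to carbon.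

Step 10
Reactants: 15 6-(2-diazoacetyl)-2-[2,4-dimethoxy-5-(triisopropylsilyloxy)phenyl]-3-(3-methylbut-2-en-1-yl)-4H-pyran-4-one, 19 triisopropyl{[2-(trimethylsilyl)ethynyl]oxy}silane
Product: 24 2-[2,4-dimethoxy-5-(triisopropylsilyloxy)phenyl]-5-hydroxy-3-(3-methylbut-2-en-1-yl)-7-(triisopropylsilyloxy)-6-(trimethylsilyl)-4H-chromen-4-one, via pyranonylketene 20 (not isolated), via siloxycyclobutenone 21 (not isolated), via dienylketene 22 (not isolated), via cyclohexadienone 23 (not isolated)
Conditions: hν (blue LEDs, ca. 440 nm), degassed toluene, rt, 19 (2–3 equiv); then 80 °C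
Reagents that add atoms: none
Why: Excitation of the long-wavelength diazo band expels N2 and the pyranonyl group shifts from the carbonyl carbon to the former diazo carbon (Wolff rearrangement, forming C8–C8a), giving ketene 20 conjugated with the pyranone C5=C6 bond. 20 adds the electron-rich alkyne 19 in a [2+2] cycloaddition in which the ketene carbonyl carbon bonds to the silicon-bearing carbon (C5–C6) and the ketene α-carbon to the oxygen-bearing carbon (C7–C8), giving 21. Warming opens 21 by reversible four-electron electrocyclic cleavage to 22, and the isomer with the pyranone cis to the ketene closes ring A by a thermal disrotatory six-electron electrocyclization between the ketene carbon and pyranone C5 (C4a–C5); 23 then enolizes to the chelated phenol 24. The closest known reaction type is the diazoketone (photo-Wolff) form of the Danheiser benzannulation as used with alkenyl and heteroaryl diazoketones and siloxyalkynes; a 4-pyranone has not yet served as the ene partner and is the new element here. No stereocentre survives: the sp3 carbons of 21 and 23 are transient and racemic. The regiochemistry needed is oxygen at C7 and silicon at C6, which the polarization of the ynol ether secures, and closure at pyranone C5, which is the only position next to the ketene-bearing carbon that carries hydrogen, the other neighbour being the ring oxygen. The chemoselectivity needed is ketene formation without excitation of the aryl pyranone or of the product flavone, which the long irradiation wavelength should secure, and survival of the ketenes, which the silylation of every phenol and the excess of 19 should secure.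

Step 11
Reactants: 24 2-[2,4-dimethoxy-5-(triisopropylsilyloxy)phenyl]-5-hydroxy-3-(3-methylbut-2-en-1-yl)-7-(triisopropylsilyloxy)-6-(trimethylsilyl)-4H-chromen-4-one
Product: 26 5,7-dihydroxy-2-(5-hydroxy-2,4-dimethoxyphenyl)-3-(3-methylbut-2-en-1-yl)-4H-chromen-4-one (artoindonesianin R), via C6-silylated triol 25 (not isolated)
Conditions: Bu4NF, THF, 0 °C; then 1 M aq. HCl, 0 °C to rt
Reagents that add atoms: none
Why: Fluoride cleaves both aryl silyl ethers; on acidification C6, which is ortho to two hydroxyls and para to O1, should be protonated at the ipso position, and the silicon-stabilized arenium ion loses the silyl group (protodesilylation). Brief exposure to dilute aqueous acid should leave the prenyl alkene untouched because no free hydroxyl lies within reach of it.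

## Compound list

1 | 5-bromo-2,4-dimethoxybenzaldehyde | COc1cc(OC)c(Br)cc1C=O | starting material
2 | 5-bromo-2,4-dimethoxyphenyl formate | O=COc1cc(Br)c(OC)cc1OC | intermediate (not isolated)
3 | 5-bromo-2,4-dimethoxyphenol | Oc1cc(Br)c(OC)cc1OC | intermediate
4 | (5-bromo-2,4-dimethoxyphenoxy)triisopropylsilane | CC(C)[Si](Oc1cc(Br)c(OC)cc1OC)(C(C)C)C(C)C | intermediate
5 | [2,4-dimethoxy-5-(triisopropylsilyloxy)phenyl]lithium | [Li]c1cc(O[Si](C(C)C)(C(C)C)C(C)C)c(OC)cc1OC | intermediate (not isolated)
6 | N,2,4-trimethoxy-N-methyl-5-(triisopropylsilyloxy)benzamide | CON(C)C(=O)c1cc(O[Si](C(C)C)(C(C)C)C(C)C)c(OC)cc1OC | intermediate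
7 | 6-methylhept-5-en-2-one | CC(=O)CCC=C(C)C | starting material
8 | diethyl oxalate | CCOC(=O)C(=O)OCC | starting material
9 | ethyl 8-methyl-2,4-dioxonon-7-enoate | CCOC(=O)C(=O)CC(=O)CCC=C(C)C | intermediate
10 | dilithium dienolate (C3,C5-dianion) of ethyl 8-methyl-2,4-dioxonon-7-enoate | [Li+].[Li+].CCOC(=O)C([O-])=CC([O-])=CCC=C(C)C | intermediate (not isolated)
11 | ethyl 5-[2,4-dimethoxy-5-(triisopropylsilyloxy)benzoyl]-8-methyl-2,4-dioxonon-7-enoate (enolizable C5, configuration undefined) | CCOC(=O)C(=O)CC(=O)C(CC=C(C)C)C(=O)c1cc(O[Si](C(C)C)(C(C)C)C(C)C)c(OC)cc1OC | intermediate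
12 | ethyl 6-[2,4-dimethoxy-5-(triisopropylsilyloxy)phenyl]-5-(3-methylbut-2-en-1-yl)-4-oxo-4H-pyran-2-carboxylate | CCOC(=O)c1cc(=O)c(CC=C(C)C)c(-c2cc(O[Si](C(C)C)(C(C)C)C(C)C)c(OC)cc2OC)o1 | intermediate
13 | 6-[2,4-dimethoxy-5-(triisopropylsilyloxy)phenyl]-5-(3-methylbut-2-en-1-yl)-4-oxo-4H-pyran-2-carboxylic acid | OC(=O)c1cc(=O)c(CC=C(C)C)c(-c2cc(O[Si](C(C)C)(C(C)C)C(C)C)c(OC)cc2OC)o1 | intermediate
14 | 6-[2,4-dimethoxy-5-(triisopropylsilyloxy)phenyl]-5-(3-methylbut-2-en-1-yl)-4-oxo-4H-pyran-2-carbonyl chloride | ClC(=O)c1cc(=O)c(CC=C(C)C)c(-c2cc(O[Si](C(C)C)(C(C)C)C(C)C)c(OC)cc2OC)o1 | intermediate (not isolated)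
15 | 6-(2-diazoacetyl)-2-[2,4-dimethoxy-5-(triisopropylsilyloxy)phenyl]-3-(3-methylbut-2-en-1-yl)-4H-pyran-4-one | [N-]=[N+]=CC(=O)c1cc(=O)c(CC=C(C)C)c(-c2cc(O[Si](C(C)C)(C(C)C)C(C)C)c(OC)cc2OC)o1 | intermediate
16 | trimethylsilylacetylene (ethynyltrimethylsilane) | C#C[Si](C)(C)C | starting material
17 | lithium (trimethylsilyl)acetylide | [Li]C#C[Si](C)(C)C | intermediate (not isolated)
18 | lithium 2-(trimethylsilyl)ethynolate | [Li]OC#C[Si](C)(C)C | intermediate (not isolated)
19 | triisopropyl{[2-(trimethylsilyl)ethynyl]oxy}silane (1-(triisopropylsilyloxy)-2-(trimethylsilyl)acetylene) | C[Si](C)(C)C#CO[Si](C(C)C)(C(C)C)C(C)C | intermediate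
20 | 2-{6-[2,4-dimethoxy-5-(triisopropylsilyloxy)phenyl]-5-(3-methylbut-2-en-1-yl)-4-oxo-4H-pyran-2-yl}ethen-1-one (ketene) | O=C=Cc1cc(=O)c(CC=C(C)C)c(-c2cc(O[Si](C(C)C)(C(C)C)C(C)C)c(OC)cc2OC)o1 | intermediate (not isolated)
21 | 4-{6-[2,4-dimethoxy-5-(triisopropylsilyloxy)phenyl]-5-(3-methylbut-2-en-1-yl)-4-oxo-4H-pyran-2-yl}-3-(triisopropylsilyloxy)-2-(trimethylsilyl)cyclobut-2-en-1-one (racemic) | O=C1C([Si](C)(C)C)=C(O[Si](C(C)C)(C(C)C)C(C)C)C1c2cc(=O)c(CC=C(C)C)c(-c3cc(O[Si](C(C)C)(C(C)C)C(C)C)c(OC)cc3OC)o2 | intermediate (not isolated)
22 | (3E)-4-{6-[2,4-dimethoxy-5-(triisopropylsilyloxy)phenyl]-5-(3-methylbut-2-en-1-yl)-4-oxo-4H-pyran-2-yl}-3-(triisopropylsilyloxy)-2-(trimethylsilyl)buta-1,3-dien-1-one (pyranone cis to the ketene carbon) | O=C=C([Si](C)(C)C)/C(O[Si](C(C)C)(C(C)C)C(C)C)=C\c1cc(=O)c(CC=C(C)C)c(-c2cc(O[Si](C(C)C)(C(C)C)C(C)C)c(OC)cc2OC)o1 | intermediate (not isolated)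
23 | 2-[2,4-dimethoxy-5-(triisopropylsilyloxy)phenyl]-3-(3-methylbut-2-en-1-yl)-7-(triisopropylsilyloxy)-6-(trimethylsilyl)-4aH-chromene-4,5-dione (racemic) | O=C1C([Si](C)(C)C)=C(O[Si](C(C)C)(C(C)C)C(C)C)C=C2OC(c3cc(O[Si](C(C)C)(C(C)C)C(C)C)c(OC)cc3OC)=C(CC=C(C)C)C(=O)C12 | intermediate (not isolated)
24 | 2-[2,4-dimethoxy-5-(triisopropylsilyloxy)phenyl]-5-hydroxy-3-(3-methylbut-2-en-1-yl)-7-(triisopropylsilyloxy)-6-(trimethylsilyl)-4H-chromen-4-one | COc1cc(OC)c(-c2oc3cc(O[Si](C(C)C)(C(C)C)C(C)C)c([Si](C)(C)C)c(O)c3c(=O)c2CC=C(C)C)cc1O[Si](C(C)C)(C(C)C)C(C)C | intermediate
25 | 5,7-dihydroxy-2-(5-hydroxy-2,4-dimethoxyphenyl)-3-(3-methylbut-2-en-1-yl)-6-(trimethylsilyl)-4H-chromen-4-one | COc1cc(OC)c(-c2oc3cc(O)c([Si](C)(C)C)c(O)c3c(=O)c2CC=C(C)C)cc1O | intermediate (not isolated)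
26 | 5,7-dihydroxy-2-(5-hydroxy-2,4-dimethoxyphenyl)-3-(3-methylbut-2-en-1-yl)-4H-chromen-4-one (artoindonesianin R) | COc1cc(OC)c(-c2oc3cc(O)cc(O)c3c(=O)c2CC=C(C)C)cc1O | target

## Step count and least certain steps

Total step count: 11. Longest linear sequence: 9 steps (1, 2, 3, 5, 6, 7, 8, 10, 11); steps 4 and 9 are side branches.

Step 10 (key step). What is most likely to go wrong:
- competing light absorption by the 2-aryl-4-pyranone, leading to pyranone photoisomerization or to photocycloaddition between the enone and the prenyl alkene;
- dimerization of ketene 20 before the hindered alkyne adds;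
- stalling at 21 if ring closure onto pyranone C5, an ene partner not yet tried in this reaction, is slow.

Fallback: the ketene is generated in the dark. Starting from 15, a silver-catalysed Wolff rearrangement in aqueous dioxane (AgO2CPh, Et3N) would give the homologous pyranylacetic acid F1. The neutral chloroenamine of step 8 would turn it into the pyranylacetyl chloride F2. Slow addition of Et3N to F2 and 19 in toluene would release 20 by dehydrochlorination, which continues through 21, 22 and 23 on warming. The route is rejoined at 24.

Step 5. What is most likely to go wrong: incomplete or misplaced second deprotonation of 9, self-condensation of 10 through its oxalyl ester, and sluggish addition to the electron-rich, ortho-substituted amide 6, so that proton transfer and decomposition win.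

Fallback: linear assembly with the most reactive electrophile reserved for the last C–C bond. Starting from 6, MeMgBr would give the aryl methyl ketone F3. C-acetylation of its lithium enolate (LiN(SiMe3)2, then N-acetylbenzotriazole) would give the aroylacetone F4. C-prenylation (prenyl bromide, K2CO3, acetone) would give the 2-prenyl diketone F5. The dianion of F5 (LiN(iPr)2, 2 equiv) would be acylated at its methyl terminus by 8. The route is rejoined at 11.

Step 6. What is most likely to go wrong: activation of the central enol oxygen, leading to vinyl chlorides that cannot close; closure through the ester carbonyl to a five-membered ring; or, if acid builds up, addition of an enol oxygen to the prenyl alkene.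

Fallback: the leaving group is installed before the acylation, so that ring closure is a base-mediated addition–elimination. Starting from 9, O-methylation of the C2 enol (HC(OMe)3, MeOH, cat. TsOH) would give the enol methyl ether F6. Kinetic deprotonation at C5 (LiN(SiMe3)2, −78 °C) and acylation with 6 would give the acylated enol ether F7. With mild base (K2CO3, MeCN) the aryl ketone enol oxygen of F7 should add to C2 and expel methanol. The route is rejoined at 12.

Step 9. What is most likely to go wrong: silylation of 18 at carbon, or a later 1,3-shift of silicon from oxygen to carbon on warming; both give a bis(silyl)ketene that cannot act as the ynol ether. Hydrolysis on handling is a further risk.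

Fallback: the silyl ynol ether is replaced by an alkyl ynol ether that is made without an ynolate. tert-Butoxyethyne F8 would be prepared from tert-butyl vinyl ether by bromination and double dehydrobromination. Irradiation of 15 with F8 under the conditions of step 10 should give the 7-tert-butyl ether F9, which already has hydrogen on C6. Me3SiOTf with 2,6-lutidine (loss of 2-methylpropene) followed by Bu4NF and aqueous work-up would then remove the tert-butyl and silyl groups. The route is rejoined at 26.

## Further compounds

F1 | step 10 | 2-{6-[2,4-dimethoxy-5-(triisopropylsilyloxy)phenyl]-5-(3-methylbut-2-en-1-yl)-4-oxo-4H-pyran-2-yl}acetic acid | OC(=O)Cc1cc(=O)c(CC=C(C)C)c(-c2cc(O[Si](C(C)C)(C(C)C)C(C)C)c(OC)cc2OC)o1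
F2 | step 10 | 2-{6-[2,4-dimethoxy-5-(triisopropylsilyloxy)phenyl]-5-(3-methylbut-2-en-1-yl)-4-oxo-4H-pyran-2-yl}acetyl chloride | ClC(=O)Cc1cc(=O)c(CC=C(C)C)c(-c2cc(O[Si](C(C)C)(C(C)C)C(C)C)c(OC)cc2OC)o1
F3 | step 5 | 1-[2,4-dimethoxy-5-(triisopropylsilyloxy)phenyl]ethan-1-one | CC(=O)c1cc(O[Si](C(C)C)(C(C)C)C(C)C)c(OC)cc1OC
F4 | step 5 | 1-[2,4-dimethoxy-5-(triisopropylsilyloxy)phenyl]butane-1,3-dione | CC(=O)CC(=O)c1cc(O[Si](C(C)C)(C(C)C)C(C)C)c(OC)cc1OC
F5 | step 5 | 1-[2,4-dimethoxy-5-(triisopropylsilyloxy)phenyl]-2-(3-methylbut-2-en-1-yl)butane-1,3-dione (enolizable, configuration undefined) | CC(=O)C(CC=C(C)C)C(=O)c1cc(O[Si](C(C)C)(C(C)C)C(C)C)c(OC)cc1OC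
F6 | step 6 | ethyl (2Z)-2-methoxy-8-methyl-4-oxonona-2,7-dienoate | CCOC(=O)/C(OC)=C/C(=O)CCC=C(C)C
F7 | step 6 | ethyl (2Z)-5-[2,4-dimethoxy-5-(triisopropylsilyloxy)benzoyl]-2-methoxy-8-methyl-4-oxonona-2,7-dienoate (enolizable C5, configuration undefined) | CCOC(=O)/C(OC)=C/C(=O)C(CC=C(C)C)C(=O)c1cc(O[Si](C(C)C)(C(C)C)C(C)C)c(OC)cc1OC
F8 | step 9 | tert-butoxyethyne | CC(C)(C)OC#C
F9 | step 9 | 7-tert-butoxy-2-[2,4-dimethoxy-5-(triisopropylsilyloxy)phenyl]-5-hydroxy-3-(3-methylbut-2-en-1-yl)-4H-chromen-4-one | COc1cc(OC)c(-c2oc3cc(OC(C)(C)C)cc(O)c3c(=O)c2CC=C(C)C)cc1O[Si](C(C)C)(C(C)C)C(C)C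
A1 | alternative 1 | 5,7-bis(methoxymethoxy)-4H-chromen-4-one | O=c1ccoc2cc(OCOC)cc(OCOC)c12
A2 | alternative 1 | [2,4-dimethoxy-5-(methoxymethoxy)phenyl]magnesium bromide | COCOc1cc([Mg]Br)c(OC)cc1OC
A3 | alternative 1 | trans-2-[2,4-dimethoxy-5-(methoxymethoxy)phenyl]-5,7-bis(methoxymethoxy)-3-(3-methylbut-2-en-1-yl)chroman-4-one (racemic, one enantiomer drawn) | O=C1[C@H](CC=C(C)C)[C@@H](c3cc(OCOC)c(OC)cc3OC)Oc2cc(OCOC)cc(OCOC)c12
A4 | alternative 1 | 2-[2,4-dimethoxy-5-(methoxymethoxy)phenyl]-5,7-bis(methoxymethoxy)-3-(3-methylbut-2-en-1-yl)-4H-chromen-4-one | COCOc1cc(-c2oc3cc(OCOC)cc(OCOC)c3c(=O)c2CC=C(C)C)c(OC)cc1OC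
A5 | alternative 2 | 2-({1-[2,4-dimethoxy-5-(methoxymethoxy)phenyl]-5-methylhex-4-en-2-yn-1-yl}oxy)-4,6-bis(methoxymethoxy)benzaldehyde (racemic) | O=Cc1c(OCOC)cc(OCOC)cc1OC(C#CC=C(C)C)c1cc(OCOC)c(OC)cc1OC
A6 | alternative 2 | (E)-2-[2,4-dimethoxy-5-(methoxymethoxy)phenyl]-5,7-bis(methoxymethoxy)-3-(3-methylbut-2-en-1-ylidene)chroman-4-one (racemic) | CC(C)=C/C=C1/C(=O)c2c(OCOC)cc(OCOC)cc2OC1c1cc(OCOC)c(OC)cc1OC
A7 | alternative 3 | 1-[5-(allyloxy)-2,4-dimethoxyphenyl]-5-methylhex-4-en-1-one | CC(C)=CCCC(=O)c1cc(OCC=C)c(OC)cc1OC
A8 | alternative 3 | 2,4,6-trifluorobenzoyl chloride | O=C(Cl)c1c(F)cc(F)cc1F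
A9 | alternative 3 | 2-[5-(allyloxy)-2,4-dimethoxyphenyl]-5,7-difluoro-3-(3-methylbut-2-en-1-yl)-4H-chromen-4-one | CC(C)=CCc1c(-c2cc(OCC=C)c(OC)cc2OC)oc2cc(F)cc(F)c2c1=O
A10 | alternative 3 | 5,7-bis(allyloxy)-2-[5-(allyloxy)-2,4-dimethoxyphenyl]-3-(3-methylbut-2-en-1-yl)-4H-chromen-4-one | CC(C)=CCc1c(-c2cc(OCC=C)c(OC)cc2OC)oc2cc(OCC=C)cc(OCC=C)c2c1=O
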